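**Assumption:** labdane numbering is used for the decalin and C11–C19 for the chain (C15 = carbinol carbon, C16 = lactone CH). Read this way the target is the 13E,15S,16S isomer, and its decalin (5α-H, 9α-H, 10β-Me, 8α-OH/8β-Me) is that of (−)-sclareol plus a 6α-hydroxyl.

## Retrosynthetic overview

1. C15–C16 (last step): enantioselective vinylogous Mukaiyama aldol of a C20 (13E)-enal with 4-methyl-2-(trimethylsilyloxy)furan; sets C15 and C16.
2. C15–O: the enal comes from a primary allylic alcohol made by rhenium-oxo 1,3-transposition of the tertiary vinyl carbinol of 6α-hydroxysclareol (C13 stereocentre spent, 13E alkene set).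
3. C6–O (key step, first in the forward direction): site- and face-selective enzymatic C–H hydroxylation of (−)-sclareol, the one oxygen that sclareol lacks.
4. Rings: none is built. Rings A and B with C5, C8, C9 and C10 come from sclareol; the butenolide ring comes from 4-methyl-2(5H)-furanone.

## Route

Step 1
Reactants: 1 (−)-sclareol [(13R)-labd-14-ene-8α,13-diol]
Product: 2 6α-hydroxysclareol [(13R)-labd-14-ene-6α,8α,13-triol]
Conditions: engineered P450 BM3 (CYP102A1) variant (E. coli lysate, 0.1 mol%), NADP+ (cat.), D-glucose (2 equiv), glucose dehydrogenase, air, KPi buffer pH 8.0, 5% DMSO, 25 °C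
Reagents that add atoms: dioxygen, O=O
Why: Proposed new method: an evolved P450 BM3 variant hydroxylates the C6 methylene of sclareol, the oxo-iron porphyrin radical cation abstracting the equatorial 6α-H (6β lies under the three syn-axial methyls C17, C19 and C20, and C7 is deactivated by the adjacent C8 carbinol) and returning oxygen on the same face, so that 6α-OH forms with retention; the design re-seats the decalin in an F87A-type pocket (added bulk at residue 328 pushes ring A off the heme, the 13-OH/vinyl tail lies in the access channel) and is optimised by saturation mutagenesis at positions 75, 78, 82, 263, 328 and 437 with LC–MS screening; the closest known reaction type is the C3 hydroxylation of sclareol and sclareolide by P450 BM3 variants.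

Step 2
Reactants: 2 6α-hydroxysclareol
Product: 4 (13E)-labd-13-ene-6α,8α,15-triol, via 6,15-bis-O-trimethylsilyl ether 3 (not isolated)
Conditions: Ph3SiOReO3 (2 mol%), BSA (3 equiv), Et2O, −50 → 0 °C; then K2CO3 (cat.), MeOH, 0 °C; E isomer isolated on AgNO3–SiO2
Reagents that add atoms: none
Why: Rhenium-oxo-catalysed 1,3-transposition of the allylic alcohol (formal [3,3] shift of the allyl perrhenate through a chair transition state) makes the C15–O bond, N,O-bis(trimethylsilyl)acetamide (BSA) drains the equilibrium by silylating the new primary hydroxyl, and the larger C12 chain sits equatorial so the 13E alkene dominates (about 3:1 expected, the Z isomer can be resubmitted).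

Step 3
Reactants: 4 (13E)-labd-13-ene-6α,8α,15-triol
Product: 5 (13E)-6α,8α-dihydroxylabd-13-en-15-al
Conditions: MnO2 (15 equiv), CH2Cl2, rt
Reagents that add atoms: none
Why: MnO2 oxidation is selective for allylic alcohols, so only the primary allylic 15-OH is oxidised while the non-allylic 6α-OH and the tertiary 8α-OH are untouched and the 13E geometry is kept.

Step 4
Reactants: 6 4-methyl-2(5H)-furanone
Product: 7 4-methyl-2-(trimethylsilyloxy)furan
Conditions: TMSOTf (1.1 equiv), Et3N (1.3 equiv), Et2O, 0 °C; distil
Reagents that add atoms: trimethylsilyl trifluoromethanesulfonate, C[Si](C)(C)OS(=O)(=O)C(F)(F)F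
Why: Soft γ-enolisation and O-silylation of the butenolide gives the aromatic 2-silyloxyfuran, the standard preparation of these vinylogous silyl ketene acetals.

Step 5
Reactants: 5 (13E)-6α,8α-dihydroxylabd-13-en-15-al; 7 4-methyl-2-(trimethylsilyloxy)furan
Product: 9 target CNP0279704.1 [(13E,15S,16S)-5-substituted 4-methylfuran-2(5H)-one of the 6α,8α-dihydroxy decalin], via 15-O-trimethylsilyl ether 8 (not isolated)
Conditions: (R)-BINOL (20 mol%), Ti(OiPr)4 (20 mol%), 7 (2.5 equiv), Et2O, −20 °C; then citric acid, MeOH–H2O, 0 °C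
Reagents that add atoms: none
Why: Catalytic enantioselective vinylogous Mukaiyama aldol in which the BINOL–Ti(OiPr)4 complex activates the aldehyde and leaves its Re face open, the silyloxyfuran attacks through C5 (γ) with its Re face in an open synclinal transition state (like combination) to give the 5,1′-threo adduct with 15S,16S configuration, and mild acid removes the transferred silyl group.

## Compound list

1 | (−)-sclareol, (13R)-labd-14-ene-8α,13-diol | C=C[C@](C)(O)CC[C@@H]1[C@@]2(C)CCCC(C)(C)[C@@H]2CC[C@@]1(C)O | starting material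
2 | 6α-hydroxysclareol, (13R)-labd-14-ene-6α,8α,13-triol | C=C[C@](C)(O)CC[C@@H]1[C@@]2(C)CCCC(C)(C)[C@@H]2[C@@H](O)C[C@@]1(C)O | intermediate
3 | (13E)-6α,15-bis(trimethylsilyloxy)labd-13-en-8α-ol | C[Si](C)(C)OC/C=C(\C)CC[C@@H]1[C@@]2(C)CCCC(C)(C)[C@@H]2[C@@H](O[Si](C)(C)C)C[C@@]1(C)O | intermediate (not isolated)
4 | (13E)-labd-13-ene-6α,8α,15-triol | OC/C=C(\C)CC[C@@H]1[C@@]2(C)CCCC(C)(C)[C@@H]2[C@@H](O)C[C@@]1(C)O | intermediate
5 | (13E)-6α,8α-dihydroxylabd-13-en-15-al | O=C/C=C(\C)CC[C@@H]1[C@@]2(C)CCCC(C)(C)[C@@H]2[C@@H](O)C[C@@]1(C)O | intermediate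
6 | 4-methyl-2(5H)-furanone | CC1=CC(=O)OC1 | starting material
7 | 4-methyl-2-(trimethylsilyloxy)furan | Cc1coc(O[Si](C)(C)C)c1 | intermediate
8 | 15-O-trimethylsilyl ether of the target (13E,15S,16S) | CC1=CC(=O)O[C@@H]1[C@@H](O[Si](C)(C)C)/C=C(\C)CC[C@@H]1[C@@]2(C)CCCC(C)(C)[C@@H]2[C@@H](O)C[C@@]1(C)O | intermediate (not isolated)
9 | CNP0279704.1, (5S)-5-[(1S,2E)-1-hydroxy-3-methyl-5-(6α,8α-dihydroxy-labdane decalin-9-yl)pent-2-enyl]-4-methylfuran-2(5H)-one | CC1=CC(=O)O[C@@H]1[C@@H](O)/C=C(\C)CC[C@@H]1[C@@]2(C)CCCC(C)(C)[C@@H]2[C@@H](O)C[C@@]1(C)O | target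

## Step count and risks

Total: 5 steps. Longest linear sequence: 4 steps (1, 2, 3, 5); step 4 makes the coupling partner.

**Step 1 (the proposed new hydroxylation).** It can fail by oxidation at the usual ring A sites (C2, C3, C18), by epoxidation of the vinyl group, or by over-oxidation to the 6-ketone. The fallback uses known chemistry and gives up the C–H oxidation. It does not set out from 1 but from purchased (+)-larixol F1 [(13S)-labda-8(17),14-diene-6α,13-diol], which replaces 1, costs more than sclareol and already carries the 6α-hydroxyl. mCPBA with NaHCO3 in CH2Cl2 at 0 °C epoxidises the exocyclic 1,1-disubstituted alkene from the open α face, not the vinyl group, to give the 8α,17-epoxide F2. LiAlH4 in THF opens it at the CH2 end to (13S)-labd-14-ene-6α,8α,13-triol F3, the C13 epimer of 2. F3 goes through step 2 unchanged, because C13 is erased there, and the fallback comes back to the route at 4.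

**Step 2.** The tertiary allylic perrhenate can ionise, after which the 8α-OH closes the 8,13-ether (manoyl oxide type) or water is lost; the E:Z ratio may also be low. The fallback sets out from 2 and comes back at 4. OsO4 (2 mol%) with NaIO4 and 2,6-lutidine in dioxane–water cleaves the vinyl carbinol to 6α,8α-dihydroxy-14,15-dinorlabdan-13-one F4. Horner–Wadsworth–Emmons olefination with triethyl phosphonoacetate and NaH in THF gives ethyl (13E)-6α,8α-dihydroxylabd-13-en-15-oate F5 (E:Z about 4:1, separable). i-Bu2AlH in CH2Cl2 at −78 °C reduces F5 to 4. No cationic intermediate is involved.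

**Step 5.** The threo:erythro ratio or the ee may be low, the free hydroxyls may bind titanium or take up silyl groups, and the (R)-BINOL facial sense is assigned by analogy. If the sense proves opposite, (S)-BINOL is used. The fallback sets out from 5 (with 7) and comes back at 9. It drops catalyst control of absolute configuration and keeps only the relative, threo-selective control of an achiral Lewis acid: BF3·OEt2 in CH2Cl2 at −78 °C. This gives 9 and its (15R,16R) threo diastereomer F6 in about equal amounts. Because the decalin is enantiopure the two are diastereomers, so 9 is isolated by chromatography at the cost of half the material.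

## Further compounds

F1 | step 1 | (+)-larixol, (13S)-labda-8(17),14-diene-6α,13-diol | C=C[C@@](C)(O)CC[C@@H]1[C@@]2(C)CCCC(C)(C)[C@@H]2[C@@H](O)CC1=C
F2 | step 1 | (13S)-8α,17-epoxylabd-14-ene-6α,13-diol | C=C[C@@](C)(O)CC[C@@H]1[C@@]2(C)CCCC(C)(C)[C@@H]2[C@@H](O)C[C@@]1(C3)O3
F3 | step 1 | (13S)-labd-14-ene-6α,8α,13-triol | C=C[C@@](C)(O)CC[C@@H]1[C@@]2(C)CCCC(C)(C)[C@@H]2[C@@H](O)C[C@@]1(C)O
F4 | step 2 | 6α,8α-dihydroxy-14,15-dinorlabdan-13-one | CC(=O)CC[C@@H]1[C@@]2(C)CCCC(C)(C)[C@@H]2[C@@H](O)C[C@@]1(C)O
F5 | step 2 | ethyl (13E)-6α,8α-dihydroxylabd-13-en-15-oate | CCOC(=O)/C=C(\C)CC[C@@H]1[C@@]2(C)CCCC(C)(C)[C@@H]2[C@@H](O)C[C@@]1(C)O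
F6 | step 5 | (15R,16R) threo diastereomer of the target | CC1=CC(=O)O[C@H]1[C@H](O)/C=C(\C)CC[C@@H]1[C@@]2(C)CCCC(C)(C)[C@@H]2[C@@H](O)C[C@@]1(C)O
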